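**Retrosynthetic overview**

1. Target 20 is the all-trans (1S,2R,3R) 1-aryltetralin-2,3-dimethanol; the last moves are reduction of the two esters on C2 and C3 and hydrogenolysis of one benzyl ether.
2. Feature the route rests on: ring A reads C5–H, C6–OMe, C7–OH, C8–OMe. C6–C7–C8 with their three oxygens are the carbon chain of 1,3-dimethoxyacetone, C5 is a formyl carbon on C4a and C8a is a ketone carbon. Ring A is therefore cut at C5–C6 and C8–C8a ([3+3] phenol annulation) and is formed last.
3. The carbocycle C1–C4/C4a/C8a is made first as a cyclohexanone by a Diels–Alder disconnection at C1–C2 and C3–C4 (1-aryl-2-silyloxybutadiene plus a fumarate). (+)-Menthyl ester auxiliaries fix C2 and C3; C1 is set by equilibration next to the ketone.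
4. The diene comes from O-benzylhomosyringic acid through its Weinreb amide and the benzyl vinyl ketone.
5. Ring order: pendant aryl ring (bought), cyclohexanone ring (step 6), ring A (step 8).

Key step: step 8

Remark: tetralin numbering (C1 aryl-bearing, C4a/C8a ring fusion) is used for the carbocycle in all intermediates; the two esters are carried as (+)-menthyl esters, which act as auxiliaries in step 6 and as hindered, base-stable spectators in step 8, and di-(+)-menthyl fumarate is made in step 5.

**Route**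

Step 1
Reactants: 1 4-hydroxy-3,5-dimethoxyphenylacetic acid
Product: 3 (4-benzyloxy-3,5-dimethoxyphenyl)acetic acid, via benzyl ester 2 (not isolated)
Conditions: BnBr (2.3 equiv), K2CO3, DMF, 60 °C; then NaOH, MeOH–H2O, 50 °C; HCl to pH 2
Reagents that add atoms: benzyl bromide, BrCc1ccccc1; sodium hydroxide, [Na+].[OH-] (oxygen of the freed carboxyl group)
Why: Williamson O-alkylation of phenoxide and carboxylate followed by saponification of the benzyl ester in the same pot, which leaves the aryl benzyl ether untouched.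

Step 2
Reactants: 3 (4-benzyloxy-3,5-dimethoxyphenyl)acetic acid
Product: 5 2-(4-benzyloxy-3,5-dimethoxyphenyl)-N-methoxy-N-methylacetamide, via acyl imidazole 4 (not isolated)
Conditions: 1,1'-carbonyldiimidazole (1.1 equiv), CH2Cl2, rt; then MeNH(OMe)·HCl (1.3 equiv), rt
Reagents that add atoms: N,O-dimethylhydroxylamine hydrochloride, CNOC.Cl; 1,1'-carbonyldiimidazole, O=C(n1ccnc1)n1ccnc1 (imidazolyl group of 4 only)
Why: Carbonyldiimidazole activation gives the acyl imidazole, which acylates N,O-dimethylhydroxylamine (Weinreb amide formation).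

Step 3
Reactants: 5 2-(4-benzyloxy-3,5-dimethoxyphenyl)-N-methoxy-N-methylacetamide
Product: 6 1-(4-benzyloxy-3,5-dimethoxyphenyl)but-3-en-2-one
Conditions: CH2=CHMgBr (2 equiv), THF, −20 → 0 °C; inverse quench into cold 1 M HCl
Reagents that add atoms: vinylmagnesium bromide, C=C[Mg]Br
Why: Weinreb ketone synthesis, in which the chelated tetrahedral magnesium adduct stops at mono-addition and the inverse acidic quench keeps the released N,O-dimethylhydroxylamine from adding to the enone.

Step 4
Reactants: 6 1-(4-benzyloxy-3,5-dimethoxyphenyl)but-3-en-2-one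
Product: 7 (1Z)-1-(4-benzyloxy-3,5-dimethoxyphenyl)-2-(tert-butyldimethylsilyloxy)buta-1,3-diene
Conditions: TBSOTf (1.2 equiv), Et3N (1.6 equiv), CH2Cl2, 0 °C
Reagents that add atoms: tert-butyldimethylsilyl trifluoromethanesulfonate, CC(C)(C)[Si](C)(C)OS(=O)(=O)C(F)(F)F
Why: Soft enolisation with silyl triflate and amine can only take place at the benzylic CH2, and the (1Z) enol ether (aryl cis to oxygen, trans to the vinyl group), the isomer that can reach the s-cis diene conformation, is expected as the less strained conjugated isomer.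

Step 5
Reactants: 8 fumaric acid; 9 (+)-menthol
Product: 10 di-(+)-menthyl fumarate
Conditions: 9 (2.2 equiv), TsOH·H2O (cat.), toluene, reflux, Dean–Stark
Reagents that add atoms: none
Why: Fischer esterification driven by azeotropic removal of water, with the E-alkene unchanged.

Step 6
Reactants: 7 (1Z)-1-(4-benzyloxy-3,5-dimethoxyphenyl)-2-(tert-butyldimethylsilyloxy)buta-1,3-diene; 10 di-(+)-menthyl fumarate
Product: 13 di-(+)-menthyl (1R,2R,3S)-3-(4-benzyloxy-3,5-dimethoxyphenyl)-4-oxocyclohexane-1,2-dicarboxylate (all-trans, all-equatorial), via silyl enol ether cycloadduct 11 (not isolated), via unequilibrated ketone 12 (not isolated)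
Conditions: Et2AlCl (1.5 equiv), toluene, −78 → −40 °C; 1 M HCl, THF, rt; then DBU (0.2 equiv), CH2Cl2, rt
Reagents that add atoms: none
Why: Lewis-acid-promoted Diels–Alder reaction under auxiliary control forms C1–C2 and C3–C4: both menthyl esters take the s-trans enoate conformation with the carbinol C–H eclipsing C=O, so the two isopropyl groups screen the same face of the fumarate; since di-(−)-menthyl fumarate gives the (S,S) diester series with simple dienes, the (+)-menthyl ester should give the required (R,R) pair at C2/C3, the E-dienophile makes the esters trans, and C1 is then set by hydrolysis of the enol ether and DBU equilibration of the benzylic α-ketone centre to the all-equatorial isomer.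

Step 7
Reactants: 13 di-(+)-menthyl (1R,2R,3S)-3-(4-benzyloxy-3,5-dimethoxyphenyl)-4-oxocyclohexane-1,2-dicarboxylate
Product: 14 di-(+)-menthyl (1R,2R,3S,5Z)-3-(4-benzyloxy-3,5-dimethoxyphenyl)-5-(hydroxymethylene)-4-oxocyclohexane-1,2-dicarboxylate
Conditions: HCO2Et (5 equiv), NaH (2.5 equiv), EtOH (cat.), THF, 0 °C → rt; cold 1 M HCl
Reagents that add atoms: ethyl formate, CCOC=O
Why: Crossed Claisen formylation is reversible and ends at the C4a methylene, because only that keto aldehyde is deprotonated to a stabilised enolate, whereas acylation at the aryl-bearing methine or at the ester α-carbons gives non-enolisable adducts that revert.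

Step 8
Reactants: 14 di-(+)-menthyl (1R,2R,3S,5Z)-3-(4-benzyloxy-3,5-dimethoxyphenyl)-5-(hydroxymethylene)-4-oxocyclohexane-1,2-dicarboxylate; 15 1,3-dimethoxyacetone
Product: 18 di-(+)-menthyl (1S,2R,3R)-1-(4-benzyloxy-3,5-dimethoxyphenyl)-7-hydroxy-6,8-dimethoxy-1,2,3,4-tetrahydronaphthalene-2,3-dicarboxylate, via ene-dione 16 (not isolated), via cyclohexadienone 17 (not isolated)
Conditions: 15 (3 equiv), NaOMe (3 equiv), MeOH–THF, 0 → 40 °C; then AcOH
Reagents that add atoms: none
Why: Under methoxide the enolate of 15 should add to the formyl carbon C5 of 14 and lose water to give ene-dione 16 (C5–C6 bond); the second methoxy-bearing α-carbon C8 then adds to the ring ketone C8a, a second water is lost, and the 4a-H cyclohexa-2,5-dienone 17 tautomerises by deprotonation at C4a to the phenoxide of 18, the only irreversible event. The closest known reaction type is the base-mediated [3+3] phenol synthesis from 2-(hydroxymethylene) ketones or vinamidinium salts and ketones with two α-methylene groups; an α,α'-dialkoxy ketone is an unusual but electronically ordinary partner. Ring A closes in a 6-(enolendo)-exo-trig aldol step. No stereocentre is created, and C1, C2 and C3 are carried through. Regiochemistry is not an issue because 15 is symmetric, so either order of the two condensations gives the same arene with the free C7 hydroxyl between two methoxy groups. The step needs C1–C3 to survive base: before aromatisation the all-equatorial ketone is the thermodynamic epimer, and afterwards the doubly benzylic C1–H is not acidic while the hindered menthyl esters and the moderate temperature hold back exchange, saponification and α-epimerisation.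

Step 9
Reactants: 18 di-(+)-menthyl (1S,2R,3R)-1-(4-benzyloxy-3,5-dimethoxyphenyl)-7-hydroxy-6,8-dimethoxy-1,2,3,4-tetrahydronaphthalene-2,3-dicarboxylate
Product: 19 (1S,2R,3R)-1-(4-benzyloxy-3,5-dimethoxyphenyl)-2,3-bis(hydroxymethyl)-6,8-dimethoxy-1,2,3,4-tetrahydronaphthalen-7-ol
Conditions: LiAlH4 (6 equiv), THF, 0 → 50 °C; aq. Rochelle salt
Reagents that add atoms: none
Why: LiAlH4 reduction of both hindered esters to primary alcohols releases the auxiliary as menthol; the phenol is only deprotonated and hydride addition does not epimerise C2 or C3.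

Step 10
Reactants: 19 (1S,2R,3R)-1-(4-benzyloxy-3,5-dimethoxyphenyl)-2,3-bis(hydroxymethyl)-6,8-dimethoxy-1,2,3,4-tetrahydronaphthalen-7-ol
Product: 20 (1S,2R,3R)-1-(4-hydroxy-3,5-dimethoxyphenyl)-2,3-bis(hydroxymethyl)-6,8-dimethoxy-1,2,3,4-tetrahydronaphthalen-7-ol (target)
Conditions: H2 (1 atm), Pd/C (10 wt%), EtOAc–MeOH, rt
Reagents that add atoms: none
Why: Catalytic hydrogenolysis cleaves only the aryl benzyl ether, since the methyl ethers, the non-benzylic primary alcohols and the C1–aryl bond are inert under these conditions.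

**Compound list**

1 | 4-hydroxy-3,5-dimethoxyphenylacetic acid (homosyringic acid) | COc1cc(CC(=O)O)cc(OC)c1O | starting material
2 | benzyl (4-benzyloxy-3,5-dimethoxyphenyl)acetate | COc1cc(CC(=O)OCc2ccccc2)cc(OC)c1OCc1ccccc1 | intermediate (not isolated)
3 | (4-benzyloxy-3,5-dimethoxyphenyl)acetic acid | COc1cc(CC(=O)O)cc(OC)c1OCc1ccccc1 | intermediate
4 | 2-(4-benzyloxy-3,5-dimethoxyphenyl)-1-(imidazol-1-yl)ethanone | COc1cc(CC(=O)n2ccnc2)cc(OC)c1OCc1ccccc1 | intermediate (not isolated)
5 | 2-(4-benzyloxy-3,5-dimethoxyphenyl)-N-methoxy-N-methylacetamide | COc1cc(CC(=O)N(C)OC)cc(OC)c1OCc1ccccc1 | intermediate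
6 | 1-(4-benzyloxy-3,5-dimethoxyphenyl)but-3-en-2-one | COc1cc(CC(=O)C=C)cc(OC)c1OCc1ccccc1 | intermediate
7 | (1Z)-1-(4-benzyloxy-3,5-dimethoxyphenyl)-2-(tert-butyldimethylsilyloxy)buta-1,3-diene | C=C/C(O[Si](C)(C)C(C)(C)C)=C/c1cc(OC)c(OCc2ccccc2)c(OC)c1 | intermediate
8 | fumaric acid | OC(=O)/C=C/C(=O)O | starting material
9 | (+)-menthol, (1S,2R,5S)-2-isopropyl-5-methylcyclohexanol | O[C@H]1C[C@@H](C)CC[C@@H]1C(C)C | starting material
10 | di-(+)-menthyl fumarate, bis[(1S,2R,5S)-menthyl] (E)-butenedioate | O=C(/C=C/C(=O)O[C@H]1C[C@@H](C)CC[C@@H]1C(C)C)O[C@H]1C[C@@H](C)CC[C@@H]1C(C)C | intermediate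
11 | di-(+)-menthyl (1R,2R)-3-(4-benzyloxy-3,5-dimethoxyphenyl)-4-(tert-butyldimethylsilyloxy)cyclohex-4-ene-1,2-dicarboxylate, trans diester, aryl-bearing carbon as epimer mixture | C1C[C@@H](C(=O)O[C@H]2C[C@@H](C)CC[C@@H]2C(C)C)[C@H](C(=O)O[C@H]2C[C@@H](C)CC[C@@H]2C(C)C)C(c2cc(OC)c(OCc3ccccc3)c(OC)c2)C(O[Si](C)(C)C(C)(C)C)=1 | intermediate (not isolated)
12 | di-(+)-menthyl (1R,2R)-3-(4-benzyloxy-3,5-dimethoxyphenyl)-4-oxocyclohexane-1,2-dicarboxylate, aryl-bearing carbon not yet equilibrated | C1C[C@@H](C(=O)O[C@H]2C[C@@H](C)CC[C@@H]2C(C)C)[C@H](C(=O)O[C@H]2C[C@@H](C)CC[C@@H]2C(C)C)C(c2cc(OC)c(OCc3ccccc3)c(OC)c2)C1=O | intermediate (not isolated)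
13 | di-(+)-menthyl (1R,2R,3S)-3-(4-benzyloxy-3,5-dimethoxyphenyl)-4-oxocyclohexane-1,2-dicarboxylate, all-trans | C1C[C@@H](C(=O)O[C@H]2C[C@@H](C)CC[C@@H]2C(C)C)[C@H](C(=O)O[C@H]2C[C@@H](C)CC[C@@H]2C(C)C)[C@@H](c2cc(OC)c(OCc3ccccc3)c(OC)c2)C1=O | intermediate
14 | di-(+)-menthyl (1R,2R,3S,5Z)-3-(4-benzyloxy-3,5-dimethoxyphenyl)-5-(hydroxymethylene)-4-oxocyclohexane-1,2-dicarboxylate, enol OH cis to the ketone | O/C=C1/C[C@@H](C(=O)O[C@H]2C[C@@H](C)CC[C@@H]2C(C)C)[C@H](C(=O)O[C@H]2C[C@@H](C)CC[C@@H]2C(C)C)[C@@H](c2cc(OC)c(OCc3ccccc3)c(OC)c2)C1=O | intermediate (key-step precursor)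
15 | 1,3-dimethoxyacetone (1,3-dimethoxypropan-2-one) | COCC(=O)COC | starting material
16 | di-(+)-menthyl (1R,2R,3S)-3-(4-benzyloxy-3,5-dimethoxyphenyl)-5-[(1E)-2,4-dimethoxy-3-oxobut-1-enyl]-4-oxocyclohexane-1,2-dicarboxylate, C5 of the ring undefined | COCC(=O)/C(OC)=C\C1C[C@@H](C(=O)O[C@H]2C[C@@H](C)CC[C@@H]2C(C)C)[C@H](C(=O)O[C@H]2C[C@@H](C)CC[C@@H]2C(C)C)[C@@H](c2cc(OC)c(OCc3ccccc3)c(OC)c2)C1=O | intermediate (not isolated)
17 | 4a-H cyclohexa-2,5-dienone tautomer of 18 (C7 ketone, C5=C6 and C8=C8a double bonds, C4a sp3 and undefined) | COc1cc([C@H]2C3=C(OC)C(=O)C(OC)=CC3C[C@@H](C(=O)O[C@H]3C[C@@H](C)CC[C@@H]3C(C)C)[C@@H]2C(=O)O[C@H]2C[C@@H](C)CC[C@@H]2C(C)C)cc(OC)c1OCc1ccccc1 | intermediate (not isolated)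
18 | di-(+)-menthyl (1S,2R,3R)-1-(4-benzyloxy-3,5-dimethoxyphenyl)-7-hydroxy-6,8-dimethoxy-1,2,3,4-tetrahydronaphthalene-2,3-dicarboxylate, all-trans | COc1cc([C@H]2c3c(cc(OC)c(O)c3OC)C[C@@H](C(=O)O[C@H]3C[C@@H](C)CC[C@@H]3C(C)C)[C@@H]2C(=O)O[C@H]2C[C@@H](C)CC[C@@H]2C(C)C)cc(OC)c1OCc1ccccc1 | intermediate (key-step product)
19 | (1S,2R,3R)-1-(4-benzyloxy-3,5-dimethoxyphenyl)-2,3-bis(hydroxymethyl)-6,8-dimethoxy-1,2,3,4-tetrahydronaphthalen-7-ol | COc1cc([C@H]2c3c(cc(OC)c(O)c3OC)C[C@@H](CO)[C@@H]2CO)cc(OC)c1OCc1ccccc1 | intermediate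
20 | (1S,2R,3R)-1-(4-hydroxy-3,5-dimethoxyphenyl)-2,3-bis(hydroxymethyl)-6,8-dimethoxy-1,2,3,4-tetrahydronaphthalen-7-ol | COc1cc([C@H]2c3c(cc(OC)c(O)c3OC)C[C@@H](CO)[C@@H]2CO)cc(OC)c1O | target

**Step count**

Total steps: 10. Longest linear sequence: 9 (steps 1–4 and 6–10; step 5 is a one-step side branch).

**Steps most likely to fail**

Step 8. The enolate of 15 is present only in low concentration and has to attack a formyl carbon that is itself part of an enolate anion. The condensation may therefore lose out to self-aldolisation of 15 or to methoxide-induced loss of the formyl group. While C8a is still a ketone, C1 can epimerise, and the aryl-axial epimer may close faster because it avoids the developing peri contact with the C8 methoxy group. Once ring A exists, long exposure to base could epimerise the ester-bearing C2. The fallback sets out from 13, bypasses 14 and comes back at 18. Ketone 13 is heated with tert-butoxybis(dimethylamino)methane (toluene, 80 °C), which reacts at the C4a methylene and should give di-(+)-menthyl (1R,2R,3S,5E)-3-(4-benzyloxy-3,5-dimethoxyphenyl)-5-(dimethylaminomethylene)-4-oxocyclohexane-1,2-dicarboxylate F1. The preformed potassium enolate of 15 (KOtBu, THF, −20 → 0 °C) then adds to this neutral vinylogous amide and expels dimethylamine, the way ketone enolates and enaminones give ene-1,5-diones in oligopyridine synthesis. This gives 16, which on warming to room temperature in the same flask should close and aromatise by way of 17 to 18 before the AcOH quench. The neutral electrophile, low temperature and short contact time reduce all three failure processes.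

Step 6. The aluminium Lewis acid may cleave the silyl enol ether or turn the cycloaddition into a stepwise Mukaiyama–Michael addition with loss of facial control, and the electron-rich diene may polymerise. The fallback sets out from 7 and 10 and comes back at 13. The two are heated without Lewis acid (toluene, 90 °C, trace of 2,6-di-tert-butyl-4-methylphenol). The thermal cycloaddition is dependable but has little facial bias, so 11 should form together with its facial diastereomer, di-(+)-menthyl (1S,2S)-3-(4-benzyloxy-3,5-dimethoxyphenyl)-4-(tert-butyldimethylsilyloxy)cyclohex-4-ene-1,2-dicarboxylate F2. Treatment with 1 M HCl/THF and then DBU converts the pair, by way of 12 and the corresponding unequilibrated ketone of the other series F3, into 13 and its all-trans diastereomer di-(+)-menthyl (1S,2S,3R)-3-(4-benzyloxy-3,5-dimethoxyphenyl)-4-oxocyclohexane-1,2-dicarboxylate F4. Because of the menthyl groups 13 and F4 are diastereomers, and 13 is separated by crystallisation or chromatography.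

Step 3. The Grignard reagent may enolise the arylacetamide, and the vinyl ketone may polymerise or take up the released hydroxylamine or a second equivalent of Grignard reagent by conjugate addition. The fallback sets out from 3, bypasses 5 and comes back at 6. Acid 3 is converted with (COCl)2 and catalytic DMF in CH2Cl2 into (4-benzyloxy-3,5-dimethoxyphenyl)acetyl chloride F5. A Stille acylation with tributyl(vinyl)stannane and PdCl2(PPh3)2 (cat.) in THF at 50 °C then gives 6 under neutral conditions, with no basic organometallic reagent and no amine present.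

**Further compounds**

F1 | step 8 | di-(+)-menthyl (1R,2R,3S,5E)-3-(4-benzyloxy-3,5-dimethoxyphenyl)-5-(dimethylaminomethylene)-4-oxocyclohexane-1,2-dicarboxylate | CN(C)/C=C1\C[C@@H](C(=O)O[C@H]2C[C@@H](C)CC[C@@H]2C(C)C)[C@H](C(=O)O[C@H]2C[C@@H](C)CC[C@@H]2C(C)C)[C@@H](c2cc(OC)c(OCc3ccccc3)c(OC)c2)C1=O
F2 | step 6 | di-(+)-menthyl (1S,2S)-3-(4-benzyloxy-3,5-dimethoxyphenyl)-4-(tert-butyldimethylsilyloxy)cyclohex-4-ene-1,2-dicarboxylate, aryl-bearing carbon as epimer mixture | C1C[C@H](C(=O)O[C@H]2C[C@@H](C)CC[C@@H]2C(C)C)[C@@H](C(=O)O[C@H]2C[C@@H](C)CC[C@@H]2C(C)C)C(c2cc(OC)c(OCc3ccccc3)c(OC)c2)C(O[Si](C)(C)C(C)(C)C)=1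
F3 | step 6 | di-(+)-menthyl (1S,2S)-3-(4-benzyloxy-3,5-dimethoxyphenyl)-4-oxocyclohexane-1,2-dicarboxylate, aryl-bearing carbon not yet equilibrated | C1C[C@H](C(=O)O[C@H]2C[C@@H](C)CC[C@@H]2C(C)C)[C@@H](C(=O)O[C@H]2C[C@@H](C)CC[C@@H]2C(C)C)C(c2cc(OC)c(OCc3ccccc3)c(OC)c2)C1=O
F4 | step 6 | di-(+)-menthyl (1S,2S,3R)-3-(4-benzyloxy-3,5-dimethoxyphenyl)-4-oxocyclohexane-1,2-dicarboxylate, all-trans | C1C[C@H](C(=O)O[C@H]2C[C@@H](C)CC[C@@H]2C(C)C)[C@@H](C(=O)O[C@H]2C[C@@H](C)CC[C@@H]2C(C)C)[C@H](c2cc(OC)c(OCc3ccccc3)c(OC)c2)C1=O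
F5 | step 3 | (4-benzyloxy-3,5-dimethoxyphenyl)acetyl chloride | COc1cc(CC(=O)Cl)cc(OC)c1OCc1ccccc1
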